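One charge, the left-handed and right-handed substrate together, is the unit here, and the partner of the dusk flask comes to 1.00 of it.

the same everywhere: racemization catalyst 27 mM
- dusk: left-handed substrate 0.65 M; right-handed substrate 0.65 M; partner 1.3 M; temperature 25 °C; the very flask that is asked about, followed so far
- summer: left-handed substrate 1.3 M; right-handed substrate 1.3 M; partner 1.3 M; temperature 10 °C; run made earlier
- flask: left-handed substrate 0.65 M; right-handed substrate 0.65 M; partner 1.30 M; temperature 25 °C; time 25 min

- dusk (time / min: left-handed product / %, left-handed substrate / %): 1.33: 9.4, 41.5; 4.00: 20.5, 35.9; 8.00: 27.7, 33.7; 10.0: 29.9, 33.6; 15.0: 32.9, 31.5; 20.0: 33.4, 31.7
- summer (time / min: left-handed product / %, left-handed substrate / %): 0.667: 1.7, 48.4; 2.00: 4.3, 46.8; 3.00: 4.8, 45.8; 5.00: 8.7, 41.9; 8.00: 12.4, 40.2; 10.0: 14.4, 39.7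

(each reading ± 0.5 percentage points)

- oak: at 25 min add partner, 50.0% of the amount charged, then wait 25 min
- maple: at 25 min raise the temperature by 15 K, then wait 25 min
- alder: change nothing and wait 25 min more
- elm: at 25 min add racemization catalyst, 100% of the amount charged, then wait 25 min
- cedar: at 25 min take out 90% of the left-handed product then present, then wait 25 min

- partner is single-handed; left-handed substrate and right-handed substrate are mirror images of each other, charged as a racemate, each of them at the stated concentration
- left-handed product that was removed still counts
- additions bring no volume worth counting
- the handed part of partner does not stay in what it makes, so the products of the two hands are mirror images too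

1. left-handed product, in percent of the left-handed substrate and right-handed substrate together first charged, at 25 min
2. which option adds most left-handed product ("none" when 2 percentage points or less is all one gets) (oak / maple / alder / elm / cedar / none)
3. left-handed product present, with what was taken out counted in, in percent of the left-handed substrate and right-handed substrate together first charged, after oak
4. left-handed product present, with what was taken out counted in, in percent of the left-handed substrate and right-handed substrate together first charged, after maple

The left-handed product of the dusk flask leaves zero at a mean slope of 0.0707 /min over the first reading. The last reading, taken as the level, over that slope gives 4.73 min, which marks the knee. The product crosses the left-handed substrate between 10.0 min and 15.0 min and reads 33.4% at 20.0 min. Between 10.0 min and 15.0 min its slope is 0.00600 /min, less than at the start, although the left-handed substrate still reads 31.5%.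

The zero of the scale is the racemic pool: this reckoning keeps both substrates equal and splits what is not left-handed product evenly between them, which gives the left-handed substrate r. At the level that makes 0.333, half of what is not left-handed product, and the reading of 31.7% lies lower.

This reckoning takes the stall for partner lost on a path of its own, which the readings do not prove. Each portion of partner then gives product with the share r/(r+a). Integrating from the start to the level gives a as partner charge minus level, over twice the logarithm of the inverse of the fraction not product: 0.819. This a is the split level, the fraction of the charge standing as left-handed substrate at which partner divides equally between product and loss.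

At the level the share is 0.289. So this reckoning puts the dusk flask at about 33.4% at 25 min. Oak adds 0.500 of a charge of partner, and at the share midway through the gain, 0.266, this reckoning puts the left-handed product at 46.7%. The other options bring no partner, so the reckoning leaves them at the level.

The forecast says “I read it as reversible reaction”. It gives 33.4% (32% to 35%) now, 39% (35.5% to 46%) after oak and 27.5% (23% to 33%) after maple, and it names cedar as best. The reckoning above differs from it on oak, on maple and on the best option.

The flask gives 33.5% at 25 min, 47.0% after oak and 33.7% after maple. The best option is oak, adding 13 percentage points, the most of the options.

    racemization catalyst ⇌ dormant form (K = 2.10, k = 0.0570 /s, Ea = 68.0 kJ/mol, ΔH = −28.0 kJ/mol)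
    partner + left-handed substrate → left-handed product (k = 0.00230 /M/s, Ea = 66.0 kJ/mol)
    partner → decomposed reagent (k = 0.00210 /s, Ea = 81.0 kJ/mol)
    partner + right-handed substrate → right-handed product (k = 2.20 × 10⁻⁴ /M/s, Ea = 70.0 kJ/mol)
    left-handed substrate + racemization catalyst ⇌ right-handed substrate + racemization catalyst, rate k5*[racemization catalyst]*[left-handed substrate] forward; the back reaction follows from the equilibrium constant (k = 0.520 /M/s, Ea = 36.0 kJ/mol)
    (constants at 25 °C)

At 25.0 min the flask holds 0.812% of its partner, and the running short of partner is the main reason for the level: with partner held, the run gives 79.0% against 33.5%. At the 31.4% left-handed substrate of the flask the split level gives a share of 0.277 for the first of oak's partner. In the neighbour flask with 2.2 M of partner, 0.692 of a charge more, the midway share 0.257 gives 51.2%. That neighbour flask gives 49.7%.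

(The data are calculated from invented constants; the scatter is artificial.)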